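**Retrosynthetic overview**
1. Target 14 is an all-cis 2,5-diaryl-3,4-dimethyloxolane (O1, C2–C5; 2S,3R,4S,5R) whose two aryl para-oxygens carry the same (1R,2S)-1-(3,4-dimethoxyphenyl)-1-hydroxypropan-2-yl chain. End game: desilylation ⇐ syn-hydrogenation of furan 12, which sets C2–C5 together.
2. Key disconnection: furan 12 ⇐ two molecules of aryl ethyl ketone 9. Oxidative enolate homocoupling makes C3–C4 and Paal–Knorr cyclodehydration makes O1–C2/O1–C5, echoing the 8–8' union of two C6–C3 units in lignan biosynthesis at the ketone oxidation level.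
3. Enabling feature: the halves O1–C2(aryl)–C3(CH3) and O1–C5(aryl)–C4(CH3) are constitutionally identical and both arms are homochiral. Furan 12 therefore has a C2 axis through O1 and the C3–C4 midpoint, its two faces are homotopic, and any all-cis hydrogenation gives one ring isomer.
4. Monomer 9 ⇐ propiovanillone 6 + (R)-α-tosyloxy ketone 5 (SN2 with inversion → 2S), chelation-controlled reduction (→ 1R), silylation; 5 ⇐ methyl (R)-lactate 1 + arylmagnesium bromide 3.
5. Ring order: the four benzene rings are purchased; the five-membered O-ring is the only ring made and the last closed (step 7, furan level), then brought to the oxolane level (step 8).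

Key step: step 7

Remark: the ring is read as all-cis (both aryl and both methyl groups on one face) and both chains as (1R,2S) (erythro); LiN(iPr)2 and ArMgBr 3 are used as purchased solutions, and Zn(BH4)2 is made from ZnCl2 and NaBH4 just before use.

**Step 1**
Reactants: 1 methyl (R)-lactate
Product: 2 (2R)-2-hydroxy-N-methoxy-N-methylpropanamide
Conditions: MeNH(OMe)·HCl, iPrMgCl, THF, −20 → 0 °C; aq. NH4Cl
Reagents that add atoms: N,O-dimethylhydroxylamine hydrochloride, CNOC.Cl
Why: Aminolysis of the ester by the magnesium amide (Weinreb amide formation) should proceed without touching the stereocentre, because the hydroxyl is deprotonated first and the resulting alkoxide is not enolised at low temperature.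

**Step 2**
Reactants: 2 (2R)-2-hydroxy-N-methoxy-N-methylpropanamide; 3 3,4-dimethoxyphenylmagnesium bromide
Product: 4 (2R)-1-(3,4-dimethoxyphenyl)-2-hydroxypropan-1-one
Conditions: ArMgBr 3 (3 equiv), THF, 0 °C → rt; aq. NH4Cl
Reagents that add atoms: none
Why: In this Weinreb ketone synthesis the first equivalent of 3 deprotonates the hydroxyl, the N-methoxy-N-methyl amide stops the addition at the ketone stage, and the magnesium alkoxide shields the α-hydrogen from enolisation so that the (R) centre is retained.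

**Step 3**
Reactants: 4 (2R)-1-(3,4-dimethoxyphenyl)-2-hydroxypropan-1-one
Product: 5 (2R)-1-(3,4-dimethoxyphenyl)-1-oxopropan-2-yl 4-methylbenzenesulfonate
Conditions: TsCl, Et3N, DMAP (cat.), CH2Cl2, 0 °C
Reagents that add atoms: 4-methylbenzenesulfonyl chloride (TsCl), Cc1ccc(S(=O)(=O)Cl)cc1
Why: O-Sulfonylation breaks no bond at the stereocentre, and the mild amine base at 0 °C should not enolise the ketone, so the (R) configuration is kept.

**Step 4**
Reactants: 5 (2R)-1-(3,4-dimethoxyphenyl)-1-oxopropan-2-yl 4-methylbenzenesulfonate; 6 propiovanillone [1-(4-hydroxy-3-methoxyphenyl)propan-1-one]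
Product: 7 (2S)-1-(3,4-dimethoxyphenyl)-2-(2-methoxy-4-propanoylphenoxy)propan-1-one
Conditions: K2CO3, DMF, rt
Reagents that add atoms: none
Why: Williamson-type SN2 displacement of the carbonyl-activated sulfonate by the phenoxide should invert the centre (R → S), and the non-nucleophilic tosylate leaving group avoids the racemising exchange that halides cause, while the weak base at rt should not epimerise the product.

**Step 5**
Reactants: 7 (2S)-1-(3,4-dimethoxyphenyl)-2-(2-methoxy-4-propanoylphenoxy)propan-1-one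
Product: 8 1-[4-{[(1R,2S)-1-(3,4-dimethoxyphenyl)-1-hydroxypropan-2-yl]oxy}-3-methoxyphenyl]propan-1-one
Conditions: Zn(BH4)2 (0.6 equiv, from ZnCl2 + NaBH4), Et2O/THF, −40 → −20 °C; aq. NH4Cl
Reagents that add atoms: none
Why: In this chelation-controlled reduction (Cram chelate model) zinc bridges the carbonyl oxygen and the α-aryloxy oxygen, hydride enters from the face of the α-hydrogen to give the anti (erythro) 1R alcohol, and the chelated, inductively activated α-aryloxy ketone should react far faster than the unactivated p-alkoxy aryl ethyl ketone at low temperature with limited hydride.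

**Step 6**
Reactants: 8 1-[4-{[(1R,2S)-1-(3,4-dimethoxyphenyl)-1-hydroxypropan-2-yl]oxy}-3-methoxyphenyl]propan-1-one
Product: 9 1-[4-{[(1R,2S)-1-(3,4-dimethoxyphenyl)-1-(triisopropylsilyloxy)propan-2-yl]oxy}-3-methoxyphenyl]propan-1-one
Conditions: TIPSOTf, 2,6-lutidine, CH2Cl2, −20 → 0 °C
Reagents that add atoms: triisopropylsilyl trifluoromethanesulfonate (TIPSOTf), CC(C)[Si](OS(=O)(=O)C(F)(F)F)(C(C)C)C(C)C
Why: Silylation of the secondary benzylic alcohol with a silyl triflate and a hindered pyridine base touches no stereocentre, and at low temperature the aryl ethyl ketone should not be converted into a silyl enol ether.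

**Step 7**
Reactants: 9 1-[4-{[(1R,2S)-1-(3,4-dimethoxyphenyl)-1-(triisopropylsilyloxy)propan-2-yl]oxy}-3-methoxyphenyl]propan-1-one (two molecules)
Product: 12 2,5-bis[4-{[(1R,2S)-1-(3,4-dimethoxyphenyl)-1-(triisopropylsilyloxy)propan-2-yl]oxy}-3-methoxyphenyl]-3,4-dimethylfuran, via lithium enolate 10 (not isolated), via 1,4-diketone 11 (not isolated)
Conditions: LiN(iPr)2 (LDA, 1.05 equiv), THF, −78 °C; CuCl2 (1.1 equiv), DMF, −78 °C → rt; aq. NH4Cl/NH3 wash, solvent switch; CSA (0.2 equiv), 4 Å MS, PhMe, 70 °C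
Reagents that add atoms: none
Why: LDA gives the (Z)-lithium enolate 10, which divalent copper oxidises by single-electron transfer to an α-keto radical (or copper-bound enolate) that joins a second unit at the α-carbons to form the C3–C4 bond of 1,4-diketone 11 as a meso/dl mixture; the sulfonic acid then drives the Paal–Knorr furan synthesis, in which the enol oxygen of one ketone adds to the other protonated carbonyl and loss of water gives the aromatic ring. The closest known reaction type is the CuCl2-mediated oxidative homocoupling of propiophenone lithium enolates to 2,3-dimethyl-1,4-diarylbutane-1,4-diones followed by their acid-catalysed cyclodehydration to 2,5-diaryl-3,4-dimethylfurans. The only ring closed is the five-membered O-ring, formed by 5-exo-trig attack of the enol oxygen on the carbonyl carbon and made irreversible by aromatisation. No new stereocentre remains: the two α-centres of 11 are erased on aromatisation, so its diastereomer ratio does not matter, and the four chain stereocentres carry no acidic hydrogen and should pass through unchanged. The selectivity needed is C–C over C–O coupling and over α-chlorination at a single enolisation site; it is secured by the one enolisable CH2 of 9, by complete enolate formation at −78 °C before the oxidant is added, and by the β-aryloxy group and bulky silyl ether that disfavour ionisation of the benzylic C–O bonds under anhydrous CSA. The product is C2-symmetric, so any minor enantiomer of the monomer should end up mainly in a separable diastereomeric dimer and the furan faces are homotopic for step 8.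

**Step 8**
Reactants: 12 2,5-bis[4-{[(1R,2S)-1-(3,4-dimethoxyphenyl)-1-(triisopropylsilyloxy)propan-2-yl]oxy}-3-methoxyphenyl]-3,4-dimethylfuran
Product: 13 (2S,3R,4S,5R)-2,5-bis[4-{[(1R,2S)-1-(3,4-dimethoxyphenyl)-1-(triisopropylsilyloxy)propan-2-yl]oxy}-3-methoxyphenyl]-3,4-dimethyloxolane (all-cis)
Conditions: H2 (4 atm), 10% Pd/C, NaHCO3, EtOAc, rt
Reagents that add atoms: none
Why: Heterogeneous hydrogenation of a 2,5-diaryl-3,4-dimethylfuran delivers all four hydrogens from the catalyst side to give the all-cis oxolane, and because the C2 axis of 12 makes its faces homotopic either face gives the same (2S,3R,4S,5R) ring, while the neutral buffered medium should suppress acid-promoted hydrogenolysis and epimerisation at the benzylic C–O bonds.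

**Step 9**
Reactants: 13 (2S,3R,4S,5R)-2,5-bis[4-{[(1R,2S)-1-(3,4-dimethoxyphenyl)-1-(triisopropylsilyloxy)propan-2-yl]oxy}-3-methoxyphenyl]-3,4-dimethyloxolane
Product: 14 (1R,2S)-1-(3,4-dimethoxyphenyl)-2-[4-[(2S,3R,4S,5R)-5-[4-[[(1R,2S)-1-(3,4-dimethoxyphenyl)-1-hydroxypropan-2-yl]oxy]-3-methoxyphenyl]-3,4-dimethyloxolan-2-yl]-2-methoxyphenoxy]propan-1-ol (target)
Conditions: TBAF, THF, 0 °C → rt; aq. NaHCO3; chromatography on Et3N-washed silica
Reagents that add atoms: none
Why: Fluoride-mediated Si–O cleavage under basic, non-acidic conditions should leave the acid-labile all-cis bis-benzylic ether ring and all eight stereocentres untouched.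

**Compound list**
1 | methyl (R)-lactate | C[C@@H](O)C(=O)OC | starting material
2 | (2R)-2-hydroxy-N-methoxy-N-methylpropanamide | C[C@@H](O)C(=O)N(C)OC | intermediate
3 | 3,4-dimethoxyphenylmagnesium bromide | COc1ccc([Mg]Br)cc1OC | starting material
4 | (2R)-1-(3,4-dimethoxyphenyl)-2-hydroxypropan-1-one | C[C@@H](O)C(=O)c1ccc(OC)c(OC)c1 | intermediate
5 | (2R)-1-(3,4-dimethoxyphenyl)-1-oxopropan-2-yl 4-methylbenzenesulfonate | C[C@@H](OS(=O)(=O)c1ccc(C)cc1)C(=O)c1ccc(OC)c(OC)c1 | intermediate
6 | propiovanillone, 1-(4-hydroxy-3-methoxyphenyl)propan-1-one | CCC(=O)c1ccc(O)c(OC)c1 | starting material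
7 | (2S)-1-(3,4-dimethoxyphenyl)-2-(2-methoxy-4-propanoylphenoxy)propan-1-one | CCC(=O)c1ccc(O[C@@H](C)C(=O)c2ccc(OC)c(OC)c2)c(OC)c1 | intermediate
8 | 1-[4-{[(1R,2S)-1-(3,4-dimethoxyphenyl)-1-hydroxypropan-2-yl]oxy}-3-methoxyphenyl]propan-1-one | CCC(=O)c1ccc(O[C@@H](C)[C@H](O)c2ccc(OC)c(OC)c2)c(OC)c1 | intermediate
9 | 1-[4-{[(1R,2S)-1-(3,4-dimethoxyphenyl)-1-(triisopropylsilyloxy)propan-2-yl]oxy}-3-methoxyphenyl]propan-1-one | CCC(=O)c1ccc(O[C@@H](C)[C@H](O[Si](C(C)C)(C(C)C)C(C)C)c2ccc(OC)c(OC)c2)c(OC)c1 | intermediate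
10 | lithium (Z)-enolate of 9 | C/C=C(\O[Li])c1ccc(O[C@@H](C)[C@H](O[Si](C(C)C)(C(C)C)C(C)C)c2ccc(OC)c(OC)c2)c(OC)c1 | intermediate
11 | 2,3-dimethyl-1,4-bis[4-{[(1R,2S)-1-(3,4-dimethoxyphenyl)-1-(triisopropylsilyloxy)propan-2-yl]oxy}-3-methoxyphenyl]butane-1,4-dione (mixture of diastereomers at C2/C3) | CC(C(=O)c1ccc(O[C@@H](C)[C@H](O[Si](C(C)C)(C(C)C)C(C)C)c2ccc(OC)c(OC)c2)c(OC)c1)C(C)C(=O)c1ccc(O[C@@H](C)[C@H](O[Si](C(C)C)(C(C)C)C(C)C)c2ccc(OC)c(OC)c2)c(OC)c1 | intermediate
12 | 2,5-bis[4-{[(1R,2S)-1-(3,4-dimethoxyphenyl)-1-(triisopropylsilyloxy)propan-2-yl]oxy}-3-methoxyphenyl]-3,4-dimethylfuran | Cc1c(-c2ccc(O[C@@H](C)[C@H](O[Si](C(C)C)(C(C)C)C(C)C)c3ccc(OC)c(OC)c3)c(OC)c2)oc(-c2ccc(O[C@@H](C)[C@H](O[Si](C(C)C)(C(C)C)C(C)C)c3ccc(OC)c(OC)c3)c(OC)c2)c1C | intermediate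
13 | (2S,3R,4S,5R)-2,5-bis[4-{[(1R,2S)-1-(3,4-dimethoxyphenyl)-1-(triisopropylsilyloxy)propan-2-yl]oxy}-3-methoxyphenyl]-3,4-dimethyloxolane (all-cis) | COc1ccc([C@@H](O[Si](C(C)C)(C(C)C)C(C)C)[C@H](C)Oc2ccc([C@H]3O[C@@H](c4ccc(O[C@@H](C)[C@H](O[Si](C(C)C)(C(C)C)C(C)C)c5ccc(OC)c(OC)c5)c(OC)c4)[C@@H](C)[C@H]3C)cc2OC)cc1OC | intermediate
14 | (1R,2S)-1-(3,4-dimethoxyphenyl)-2-[4-[(2S,3R,4S,5R)-5-[4-[[(1R,2S)-1-(3,4-dimethoxyphenyl)-1-hydroxypropan-2-yl]oxy]-3-methoxyphenyl]-3,4-dimethyloxolan-2-yl]-2-methoxyphenoxy]propan-1-ol | COc1ccc([C@@H](O)[C@H](C)Oc2ccc([C@H]3O[C@@H](c4ccc(O[C@@H](C)[C@H](O)c5ccc(OC)c(OC)c5)c(OC)c4)[C@@H](C)[C@H]3C)cc2OC)cc1OC | target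

**Step count and risks**

Total step count: 9. Longest linear sequence: 9 steps (1 → 2 → 4 → 5 → 7 → 8 → 9 → 12 → 13 → 14).

Steps most likely to fail:

Step 7. The copper-mediated coupling may stall at low conversion or divert to α-chlorination and C–O coupling, and the silyl ethers may be partly lost in the acid stage. The fallback makes the C3–C4 bond by ionic alkylation instead of oxidation. It sets out from 9: one portion is converted through enolate 10 and N-bromosuccinimide (THF, −78 °C) into 2-bromo-1-[4-{[(1R,2S)-1-(3,4-dimethoxyphenyl)-1-(triisopropylsilyloxy)propan-2-yl]oxy}-3-methoxyphenyl]propan-1-one F1. A second portion of enolate 10 (THF/DMPU, −78 → 0 °C) is then alkylated by F1 in an SN2 reaction. This gives diketone 11, where the fallback rejoins the route for the CSA cyclodehydration to 12.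

Step 5. The two aryl ketones may not be differentiated well enough (over-reduction of the propanoyl group), and weak chelation by the aryloxy oxygen may erode facial selectivity. The fallback removes the competing ketone and uses reagent control. It sets out from tosylate 5, which is combined with commercial 4-bromo-2-methoxyphenol (K2CO3, DMF, rt) to give (2S)-2-(4-bromo-2-methoxyphenoxy)-1-(3,4-dimethoxyphenyl)propan-1-one F2. Corey–Bakshi–Shibata reduction with BH3·SMe2 and the (R)-B-methyl oxazaborolidine (aryl as the large group, hydride to the same face as in the chelate model) should give (1R,2S)-2-(4-bromo-2-methoxyphenoxy)-1-(3,4-dimethoxyphenyl)propan-1-ol F3. Silylation with TIPSOTf and 2,6-lutidine gives the silyl ether [(1R,2S)-2-(4-bromo-2-methoxyphenoxy)-1-(3,4-dimethoxyphenyl)propoxy]triisopropylsilane F4. Bromine–lithium exchange (n-BuLi, THF, −78 °C) gives the aryllithium F5, which is acylated with N-methoxy-N-methylpropanamide. The fallback comes back to the route at 9.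

Step 8. The benzylic ring C–O bonds of the product may undergo hydrogenolysis, hydrogen uptake on the crowded tetrasubstituted furan bearing two bulky chains may be slow, and C2/C5 may epimerise on an acidic catalyst surface. The fallback hydrogenates the ring before the chains are attached and finishes in two directions. It sets out from 6, which is benzylated (BnBr, K2CO3, DMF) to 1-[4-(benzyloxy)-3-methoxyphenyl]propan-1-one F6. The conditions of step 7 convert F6 through its lithium (Z)-enolate F7 and 1,4-bis[4-(benzyloxy)-3-methoxyphenyl]-2,3-dimethylbutane-1,4-dione F8 into 2,5-bis[4-(benzyloxy)-3-methoxyphenyl]-3,4-dimethylfuran F9. Hydrogenation (H2, Pd/C, EtOAc) should remove both benzyl groups and saturate the ring to the meso all-cis bisphenol 4,4'-[(2R,3S,4R,5S)-3,4-dimethyloxolane-2,5-diyl]bis(2-methoxyphenol) F10. Double O-alkylation with tosylate 5 (K2CO3, DMF) gives the bis(aryloxy ketone) (2S,2'S)-2,2'-{[(2R,3S,4R,5S)-3,4-dimethyloxolane-2,5-diyl]bis[(2-methoxy-4,1-phenylene)oxy]}bis[1-(3,4-dimethoxyphenyl)propan-1-one] F11. Double Zn(BH4)2 reduction as in step 5 then comes back to the route at target 14.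

**Further compounds**
F1 | step 7 | 2-bromo-1-[4-{[(1R,2S)-1-(3,4-dimethoxyphenyl)-1-(triisopropylsilyloxy)propan-2-yl]oxy}-3-methoxyphenyl]propan-1-one (epimer mixture at the CHBr carbon) | CC(Br)C(=O)c1ccc(O[C@@H](C)[C@H](O[Si](C(C)C)(C(C)C)C(C)C)c2ccc(OC)c(OC)c2)c(OC)c1
F2 | step 5 | (2S)-2-(4-bromo-2-methoxyphenoxy)-1-(3,4-dimethoxyphenyl)propan-1-one | COc1cc(Br)ccc1O[C@@H](C)C(=O)c1ccc(OC)c(OC)c1
F3 | step 5 | (1R,2S)-2-(4-bromo-2-methoxyphenoxy)-1-(3,4-dimethoxyphenyl)propan-1-ol | COc1cc(Br)ccc1O[C@@H](C)[C@H](O)c1ccc(OC)c(OC)c1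
F4 | step 5 | [(1R,2S)-2-(4-bromo-2-methoxyphenoxy)-1-(3,4-dimethoxyphenyl)propoxy]triisopropylsilane | COc1cc(Br)ccc1O[C@@H](C)[C@H](O[Si](C(C)C)(C(C)C)C(C)C)c1ccc(OC)c(OC)c1
F5 | step 5 | aryllithium from F4, [4-{[(1R,2S)-1-(3,4-dimethoxyphenyl)-1-(triisopropylsilyloxy)propan-2-yl]oxy}-3-methoxyphenyl]lithium | COc1cc([Li])ccc1O[C@@H](C)[C@H](O[Si](C(C)C)(C(C)C)C(C)C)c1ccc(OC)c(OC)c1
F6 | step 8 | 1-[4-(benzyloxy)-3-methoxyphenyl]propan-1-one | CCC(=O)c1ccc(OCc2ccccc2)c(OC)c1
F7 | step 8 | lithium (Z)-enolate of F6 | C/C=C(\O[Li])c1ccc(OCc2ccccc2)c(OC)c1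
F8 | step 8 | 1,4-bis[4-(benzyloxy)-3-methoxyphenyl]-2,3-dimethylbutane-1,4-dione (diastereomer mixture) | CC(C(=O)c1ccc(OCc2ccccc2)c(OC)c1)C(C)C(=O)c1ccc(OCc2ccccc2)c(OC)c1
F9 | step 8 | 2,5-bis[4-(benzyloxy)-3-methoxyphenyl]-3,4-dimethylfuran | Cc1c(-c2ccc(OCc3ccccc3)c(OC)c2)oc(-c2ccc(OCc3ccccc3)c(OC)c2)c1C
F10 | step 8 | 4,4'-[(2R,3S,4R,5S)-3,4-dimethyloxolane-2,5-diyl]bis(2-methoxyphenol) (meso, all-cis) | COc1cc([C@H]2O[C@@H](c3ccc(O)c(OC)c3)[C@@H](C)[C@H]2C)ccc1O
F11 | step 8 | (2S,2'S)-2,2'-{[(2R,3S,4R,5S)-3,4-dimethyloxolane-2,5-diyl]bis[(2-methoxy-4,1-phenylene)oxy]}bis[1-(3,4-dimethoxyphenyl)propan-1-one] | COc1ccc(C(=O)[C@H](C)Oc2ccc([C@H]3O[C@@H](c4ccc(O[C@@H](C)C(=O)c5ccc(OC)c(OC)c5)c(OC)c4)[C@@H](C)[C@H]3C)cc2OC)cc1OC
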